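**Retrosynthetic overview**
- Feature: in ring A, O1 is bound to C8a, which is ortho to C4a (the carbon carrying the C4 methylene) and meta to the C7 hydroxyl. C8a is therefore the β-carbon of the cyclohexa-2,5-dienone formed when a plain 4-alkylphenol is dearomatised at C4a.
- Last skeletal bond, O1–C8a: the C2 alcohol adds in oxa-Michael fashion to a 4-alkyl-4-methoxycyclohexadienone, then methanol is lost from C4a to rebuild ring A. Only removal of the O3' silyl group follows.
- The dienone comes from PhI(OAc)2/MeOH oxidation of a (2S)-2-aryl-3-(4-hydroxyphenyl)propanol whose C2 oxygen is masked. C3 and the C3–C4 bond come from an Evans benzylation of the ring B arylacetyl imide.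
- Ring B comes from 2,6-dimethoxyphenol by O-silylation, 3,5-dibromination, mono Br/Li exchange with ethylene oxide (C1' arm) and γ-selective Suzuki–Miyaura reverse prenylation (C5').
- Ring order: rings A and B are bought as arenes, and ring C is the only ring that is formed, at the end.

Key step: step 15

Remark: isoflavan numbering (O1, C2, C3, C4, C4a, C5–C8, C8a; ring B primed) is used for all intermediates, and Ar stands for 2,4-dimethoxy-5-(2-methylbut-3-en-2-yl)-3-(triisopropylsilyloxy)phenyl.

**Route**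

Step 1
Reactants: 1 2,6-dimethoxyphenol
Product: 2 (2,6-dimethoxyphenoxy)triisopropylsilane
Conditions: TIPSCl, imidazole, DMF, rt → 40 °C
Reagents that add atoms: triisopropylsilyl chloride, CC(C)[Si](Cl)(C(C)C)C(C)C
Why: Imidazole-promoted O-silylation of the phenol; the bulky silyl group should survive the organolithium, aqueous phosphate, hydride and acid used later, and it makes the central oxygen the weakest donor of the ring.

Step 2
Reactants: 2 (2,6-dimethoxyphenoxy)triisopropylsilane
Product: 3 (3,5-dibromo-2,6-dimethoxyphenoxy)triisopropylsilane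
Conditions: NBS (2.1 equiv), MeCN, 0 °C → rt
Reagents that add atoms: N-bromosuccinimide, O=C1CCC(=O)N1Br
Why: Electrophilic aromatic bromination; C3 and C5 are each ortho to one methoxy group and para to the other, whereas C4 is para only to the twisted, weakly donating silyloxy group, so the symmetrical 3,5-dibromide is expected.

Step 3
Reactants: 3 (3,5-dibromo-2,6-dimethoxyphenoxy)triisopropylsilane; 4 ethylene oxide
Product: 6 2-[5-bromo-2,4-dimethoxy-3-(triisopropylsilyloxy)phenyl]ethanol, via aryllithium 5 (not isolated)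
Conditions: n-BuLi (1.0 equiv), THF, −78 °C; ethylene oxide (3 equiv), then BF3·OEt2 (1.2 equiv), −78 °C; H2O
Reagents that add atoms: none
Why: Bromine–lithium exchange followed by Lewis-acid-assisted epoxide opening; the two bromines are equivalent by symmetry so one equivalent of n-BuLi gives a single monolithio species, lithium sits meta to the silyloxy group (no retro-Brook shift), and the fast opening at −78 °C forestalls bromine scrambling.

Step 4
Reactants: 6 2-[5-bromo-2,4-dimethoxy-3-(triisopropylsilyloxy)phenyl]ethanol; 7 3-methyl-2-butenylboronic acid pinacol ester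
Product: 8 2-Ar-ethanol, that is 2-[2,4-dimethoxy-5-(2-methylbut-3-en-2-yl)-3-(triisopropylsilyloxy)phenyl]ethanol
Conditions: Pd(OAc)2 (4 mol %), JackiePhos (8 mol %), K3PO4 (3 equiv, aq), MeCN, 70 °C
Reagents that add atoms: none
Why: γ-Selective Suzuki–Miyaura allyl–aryl coupling; the prenylboronate transmetalates in SE2' fashion so that palladium is bound to the tertiary allyl terminus, and the bulky, electron-poor biarylphosphine should make C–C reductive elimination faster than σ–π–σ drift to the primary terminus, giving the 1,1-dimethylallyl rather than the prenyl group at C5'.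

Step 5
Reactants: 8 2-Ar-ethanol
Product: 10 2-Ar-acetic acid, via arylacetaldehyde 9 (not isolated)
Conditions: TEMPO (0.2 equiv), PhI(OAc)2 (2.2 equiv), MeCN–H2O (1:1), rt
Reagents that add atoms: water, O
Why: Oxoammonium (TEMPO) oxidation with PhI(OAc)2 as terminal oxidant takes the primary alcohol through the aldehyde hydrate to the acid, without affecting the vinyl group, the aryl silyl ether or the fully O-capped arene.

Step 6
Reactants: 10 2-Ar-acetic acid; 11 (S)-4-benzyl-2-oxazolidinone
Product: 13 (4S)-4-benzyl-3-(2-Ar-acetyl)oxazolidin-2-one, via mixed pivalic anhydride 12 (not isolated)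
Conditions: PivCl, Et3N, THF, −20 °C; then 11, LiCl, −20 °C → rt
Reagents that add atoms: none
Why: Mixed-anhydride N-acylation of the auxiliary under LiCl/Et3N activation; attack occurs at the less hindered arylacetyl carbonyl and no strong base meets the aryl silyl ether.

Step 7
Reactants: 14 4-hydroxybenzyl alcohol
Product: 15 4-(allyloxy)benzyl alcohol
Conditions: allyl bromide, K2CO3, acetone, reflux
Reagents that add atoms: allyl bromide, C=CCBr
Why: Williamson etherification in which K2CO3 deprotonates only the phenol; an allyl ether is chosen for O7 because its later removal is orthogonal to both silyl ethers of the route.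

Step 8
Reactants: 15 4-(allyloxy)benzyl alcohol
Product: 16 4-(allyloxy)benzyl bromide
Conditions: PBr3 (0.4 equiv), Et2O, 0 °C; used crude
Reagents that add atoms: phosphorus tribromide, BrP(Br)Br
Why: Substitution of the activated benzylic alcohol by bromide through its phosphite ester; the reactive bromide is used at once.

Step 9
Reactants: 13 (4S)-4-benzyl-3-(2-Ar-acetyl)oxazolidin-2-one; 16 4-(allyloxy)benzyl bromide
Product: 18 (4S)-4-benzyl-3-{(2S)-3-[4-(allyloxy)phenyl]-2-Ar-propanoyl}oxazolidin-2-one, via sodium Z-enolate 17 (not isolated)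
Conditions: NaN(SiMe3)2 (1.05 equiv), THF, −78 °C; 16, −78 → −40 °C; AcOH quench
Reagents that add atoms: none
Why: Evans asymmetric alkylation; the sodium-chelated Z-enolate is shielded on one face by the benzyl group of the (S)-auxiliary, so the benzylic bromide forms C3–C4 on the open face and sets C3 as S (priorities C=O > Ar > CH2Ar'), and the minor diastereomer can be removed by chromatography.

Step 10
Reactants: 18 (4S)-4-benzyl-3-{(2S)-3-[4-(allyloxy)phenyl]-2-Ar-propanoyl}oxazolidin-2-one
Product: 19 (2S)-3-[4-(allyloxy)phenyl]-2-Ar-propan-1-ol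
Conditions: LiBH4, MeOH (1 equiv), Et2O, 0 °C
Reagents that add atoms: none
Why: Reductive cleavage of the imide by hydride attack at the exocyclic carbonyl; the medium is weakly basic, so the α-aryl centre should not epimerise, and the descriptor stays S (CH2OH > Ar > CH2Ar').

Step 11
Reactants: 19 (2S)-3-[4-(allyloxy)phenyl]-2-Ar-propan-1-ol
Product: 20 triethylsilyl ether of 19
Conditions: TESCl, imidazole, CH2Cl2, 0 °C
Reagents that add atoms: triethylsilyl chloride, CC[Si](Cl)(CC)CC
Why: O-Silylation masks the C2 hydroxyl, which would otherwise spirocyclise onto C4a during the oxidation; a silyl ether is preferred to an ester because it is later removed without base or methoxide, both of which would add to the dienone.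

Step 12
Reactants: 20 triethylsilyl ether of 19
Product: 21 4-[(2S)-2-Ar-3-(triethylsilyloxy)propyl]phenol
Conditions: Pd(PPh3)4 (5 mol %), morpholine (5 equiv), THF, rt
Reagents that add atoms: none
Why: Tsuji–Trost-type deallylation; zerovalent palladium ionises the aryl allyl ether and morpholine traps the π-allyl fragment, while the 1,1-dimethylallyl group carries no leaving group and both silyl ethers are inert.

Step 13
Reactants: 21 4-[(2S)-2-Ar-3-(triethylsilyloxy)propyl]phenol
Product: 22 4-[(2S)-2-Ar-3-(triethylsilyloxy)propyl]-4-methoxycyclohexa-2,5-dien-1-one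
Conditions: PhI(OAc)2 (1.1 equiv), MeOH, 0 °C
Reagents that add atoms: methanol, CO
Why: Oxidative dearomatisation of a 4-alkylphenol; ligand exchange at PhI(OAc)2 and departure of PhI make C4a electrophilic and solvent methanol is captured there, ring B has no free hydroxyl to be oxidised, and C4a carries two identical enone arms so no stereocentre arises.

Step 14
Reactants: 22 4-[(2S)-2-Ar-3-(triethylsilyloxy)propyl]-4-methoxycyclohexa-2,5-dien-1-one
Product: 23 4-[(2S)-2-Ar-3-hydroxypropyl]-4-methoxycyclohexa-2,5-dien-1-one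
Conditions: AcOH–THF–H2O (3:3:1), rt
Reagents that add atoms: none
Why: Mild acidic hydrolysis of a primary triethylsilyl ether; the hindered aryl triisopropylsilyl ether is untouched, and acetic acid is too weak to drive the conjugate addition at a useful rate, so the free alcohol should be isolable.

Step 15
Reactants: 23 4-[(2S)-2-Ar-3-hydroxypropyl]-4-methoxycyclohexa-2,5-dien-1-one
Product: 25 (3S)-3-Ar-chroman-7-ol, via oxa-Michael adduct 24 (not isolated)
Conditions: TsOH·H2O (10 mol %), CH2Cl2 (0.02 M), 0 °C → rt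
Reagents that add atoms: none
Why: Protonation of the dienone carbonyl lets the C2 hydroxyl add to the β-carbon C8a (oxa-Michael), which makes O1–C8a and gives the hexahydrochromenone 24; 24 enolises toward C8 to a cyclohexadienol that is formally the methanol adduct of the arene, its protonated tertiary allylic C4a methoxy group ionises to an arenium ion, and loss of H8a returns aromatic ring A with the C7 hydroxyl free. The closest known reaction types are the Brønsted-acid-catalysed intramolecular oxa-Michael addition of tethered alcohols to 4,4-disubstituted cyclohexadienones and the conjugate addition–rearomatisation of quinol ethers and quinone monoketals to meta-substituted phenols, run here in one flask. Ring C closes in the 6-exo-trig mode. No new stereocentre survives: the two enone arms are diastereotopic and 24 may form as a mixture at C4a and C8a, but both carbons become sp2, while C3 lies next to no carbonyl or cation and keeps its S configuration. The step needs O-attack to beat the 1,2-shift of C4 (dienone–phenol rearrangement), conjugate attack by C6' of ring B and addition of liberated methanol. The three-carbon tether, a weak catalytic acid, high dilution in a non-nucleophilic solvent, and the position of C6' beside the tertiary alkyl group with only the para silyloxy group as donor should secure this.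

Step 16
Reactants: 25 (3S)-3-Ar-chroman-7-ol
Product: 26 (3S)-3-[3-hydroxy-2,4-dimethoxy-5-(2-methylbut-3-en-2-yl)phenyl]chroman-7-ol
Conditions: Bu4NF, AcOH (1:1, 1.5 equiv), THF, 0 °C → rt
Reagents that add atoms: none
Why: Fluoride-induced cleavage of the aryl silyl ether, buffered so that the electron-rich phenols are not left as phenoxides; no other group responds to fluoride and C3 is untouched.

**Compound list**
1 | 2,6-dimethoxyphenol | COc1cccc(OC)c1O | starting material
2 | (2,6-dimethoxyphenoxy)triisopropylsilane | COc1cccc(OC)c1O[Si](C(C)C)(C(C)C)C(C)C | intermediate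
3 | (3,5-dibromo-2,6-dimethoxyphenoxy)triisopropylsilane | COc1c(Br)cc(Br)c(OC)c1O[Si](C(C)C)(C(C)C)C(C)C | intermediate
4 | ethylene oxide | C1CO1 | starting material
5 | 5-bromo-2,4-dimethoxy-3-(triisopropylsilyloxy)phenyllithium (not isolated) | COc1c([Li])cc(Br)c(OC)c1O[Si](C(C)C)(C(C)C)C(C)C | intermediate
6 | 2-[5-bromo-2,4-dimethoxy-3-(triisopropylsilyloxy)phenyl]ethanol | OCCc1cc(Br)c(OC)c(O[Si](C(C)C)(C(C)C)C(C)C)c1OC | intermediate
7 | 3-methyl-2-butenylboronic acid pinacol ester | CC(C)=CCB1OC(C)(C)C(C)(C)O1 | starting material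
8 | 2-[2,4-dimethoxy-5-(2-methylbut-3-en-2-yl)-3-(triisopropylsilyloxy)phenyl]ethanol | OCCc1cc(C(C)(C)C=C)c(OC)c(O[Si](C(C)C)(C(C)C)C(C)C)c1OC | intermediate
9 | 2-Ar-acetaldehyde (not isolated) | O=CCc1cc(C(C)(C)C=C)c(OC)c(O[Si](C(C)C)(C(C)C)C(C)C)c1OC | intermediate
10 | 2-Ar-acetic acid | OC(=O)Cc1cc(C(C)(C)C=C)c(OC)c(O[Si](C(C)C)(C(C)C)C(C)C)c1OC | intermediate
11 | (S)-4-benzyl-2-oxazolidinone | O=C1N[C@@H](Cc2ccccc2)CO1 | starting material
12 | 2-Ar-acetic pivalic anhydride (not isolated) | CC(C)(C)C(=O)OC(=O)Cc1cc(C(C)(C)C=C)c(OC)c(O[Si](C(C)C)(C(C)C)C(C)C)c1OC | intermediate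
13 | (4S)-4-benzyl-3-(2-Ar-acetyl)oxazolidin-2-one | O=C1OC[C@H](Cc2ccccc2)N1C(=O)Cc1cc(C(C)(C)C=C)c(OC)c(O[Si](C(C)C)(C(C)C)C(C)C)c1OC | intermediate
14 | 4-hydroxybenzyl alcohol | OCc1ccc(O)cc1 | starting material
15 | 4-(allyloxy)benzyl alcohol | C=CCOc1ccc(CO)cc1 | intermediate
16 | 4-(allyloxy)benzyl bromide | C=CCOc1ccc(CBr)cc1 | intermediate
17 | sodium Z-enolate of 13 (not isolated) | [Na+].[O-]/C(=C\c1cc(C(C)(C)C=C)c(OC)c(O[Si](C(C)C)(C(C)C)C(C)C)c1OC)N1[C@@H](Cc2ccccc2)COC1=O | intermediate
18 | (4S)-4-benzyl-3-{(2S)-3-[4-(allyloxy)phenyl]-2-Ar-propanoyl}oxazolidin-2-one | O=C1OC[C@H](Cc2ccccc2)N1C(=O)[C@@H](Cc1ccc(OCC=C)cc1)c1cc(C(C)(C)C=C)c(OC)c(O[Si](C(C)C)(C(C)C)C(C)C)c1OC | intermediate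
19 | (2S)-3-[4-(allyloxy)phenyl]-2-Ar-propan-1-ol | OC[C@@H](Cc1ccc(OCC=C)cc1)c1cc(C(C)(C)C=C)c(OC)c(O[Si](C(C)C)(C(C)C)C(C)C)c1OC | intermediate
20 | triethylsilyl ether of 19, (2S) | CC[Si](CC)(CC)OC[C@@H](Cc1ccc(OCC=C)cc1)c1cc(C(C)(C)C=C)c(OC)c(O[Si](C(C)C)(C(C)C)C(C)C)c1OC | intermediate
21 | 4-[(2S)-2-Ar-3-(triethylsilyloxy)propyl]phenol | CC[Si](CC)(CC)OC[C@@H](Cc1ccc(O)cc1)c1cc(C(C)(C)C=C)c(OC)c(O[Si](C(C)C)(C(C)C)C(C)C)c1OC | intermediate
22 | 4-[(2S)-2-Ar-3-(triethylsilyloxy)propyl]-4-methoxycyclohexa-2,5-dien-1-one | CC[Si](CC)(CC)OC[C@@H](CC1(OC)C=CC(=O)C=C1)c1cc(C(C)(C)C=C)c(OC)c(O[Si](C(C)C)(C(C)C)C(C)C)c1OC | intermediate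
23 | 4-[(2S)-2-Ar-3-hydroxypropyl]-4-methoxycyclohexa-2,5-dien-1-one (key-step precursor) | OC[C@@H](CC1(OC)C=CC(=O)C=C1)c1cc(C(C)(C)C=C)c(OC)c(O[Si](C(C)C)(C(C)C)C(C)C)c1OC | intermediate
24 | (3S)-3-Ar-4a-methoxy-2,3,4,4a,8,8a-hexahydro-7H-chromen-7-one, mixture at C4a and C8a (not isolated) | O=C1C=CC2(OC)C[C@@H](c3cc(C(C)(C)C=C)c(OC)c(O[Si](C(C)C)(C(C)C)C(C)C)c3OC)COC2C1 | intermediate
25 | (3S)-3-Ar-chroman-7-ol (key-step product) | C=CC(C)(C)c1cc([C@H]2COc3cc(O)ccc3C2)c(OC)c(O[Si](C(C)C)(C(C)C)C(C)C)c1OC | intermediate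
26 | (3S)-3-[3-hydroxy-2,4-dimethoxy-5-(2-methylbut-3-en-2-yl)phenyl]chroman-7-ol | C=CC(C)(C)c1cc([C@H]2COc3cc(O)ccc3C2)c(OC)c(O)c1OC | target

**Step count**
Total step count: 16. Longest linear sequence: 14 (steps 1–6, then 9–16). Steps 7–8 form the two-step side branch.

**Steps most likely to fail**

1. Step 15. The conjugate adduct may form but retain its C4a methoxy group. The stronger acid then needed could start migration of the C4 methylene or conjugate attack by C6' of ring B.
   - Fallback: give up the dearomatisation and close O1–C8a by an intramolecular Buchwald–Hartwig etherification. This sets out from 13 and returns at 26.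
   - Commercial 3-bromo-4-methylphenol is silylated (TIPSCl, imidazole, DMF) to (3-bromo-4-methylphenoxy)triisopropylsilane F1. Radical bromination at the methyl group (NBS, AIBN, PhCF3, reflux) gives [3-bromo-4-(bromomethyl)phenoxy]triisopropylsilane F2.
   - The sodium enolate of 13 is alkylated with F2 under the conditions of step 9 to (4S)-4-benzyl-3-{(2S)-2-Ar-3-[2-bromo-4-(triisopropylsilyloxy)phenyl]propanoyl}oxazolidin-2-one F3. LiBH4 then gives (2S)-2-Ar-3-[2-bromo-4-(triisopropylsilyloxy)phenyl]propan-1-ol F4.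
   - Pd(OAc)2, 2-(di-tert-butylphosphino)-1,1'-binaphthyl and Cs2CO3 in toluene at 70 °C close ring C to (3S)-3-Ar-7-(triisopropylsilyloxy)chroman F5. Bu4NF/AcOH removes both silyl groups to give 26.

2. Step 4. Oxidative addition at the electron-rich, ortho-substituted bromide may be slow, and σ–π–σ isomerisation of the allylpalladium species may erode the branched selectivity toward the linear prenyl isomer.
   - Fallback: build the quaternary carbon first and the vinyl group afterwards. This sets out from 6 and returns at 8.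
   - Palladium-catalysed α-arylation of isobutyraldehyde with 6 ([Pd(allyl)Cl]2, Q-phos, Cs2CO3, THF, 80 °C) gives 2-[5-(2-hydroxyethyl)-2,4-dimethoxy-3-(triisopropylsilyloxy)phenyl]-2-methylpropanal F6.
   - Wittig methylenation (Ph3PCH3Br, KOt-Bu, excess, THF, 0 °C → rt) converts F6 into 8.

3. Step 13. Loss of a C4 proton to a para-quinone methide, or capture of the electrophilic C4a by ring B instead of methanol, may lower the return of dienone.
   - Fallback: dearomatise with singlet oxygen instead of PhI(OAc)2 and carry a C4a hydroxyl as the leaving group. This sets out from 21 and returns at 25.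
   - KHSO5 (used as the triple salt 2KHSO5·KHSO4·K2SO4) with NaHCO3 in MeCN–H2O generates singlet oxygen, which adds para to the phenol to give 4-hydroperoxy-4-[(2S)-2-Ar-3-(triethylsilyloxy)propyl]cyclohexa-2,5-dien-1-one F7. The vinyl group has no allylic hydrogen for an ene reaction.
   - Me2S reduces F7 to 4-hydroxy-4-[(2S)-2-Ar-3-(triethylsilyloxy)propyl]cyclohexa-2,5-dien-1-one F8. AcOH–THF–H2O then frees 4-hydroxy-4-[(2S)-2-Ar-3-hydroxypropyl]cyclohexa-2,5-dien-1-one F9.
   - Catalytic TsOH in CH2Cl2, as in step 15, gives 25 with water leaving from C4a.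

**Further compounds**
F1 | step 15 | (3-bromo-4-methylphenoxy)triisopropylsilane | Cc1ccc(O[Si](C(C)C)(C(C)C)C(C)C)cc1Br
F2 | step 15 | [3-bromo-4-(bromomethyl)phenoxy]triisopropylsilane | BrCc1ccc(O[Si](C(C)C)(C(C)C)C(C)C)cc1Br
F3 | step 15 | (4S)-4-benzyl-3-{(2S)-2-Ar-3-[2-bromo-4-(triisopropylsilyloxy)phenyl]propanoyl}oxazolidin-2-one | O=C1OC[C@H](Cc2ccccc2)N1C(=O)[C@@H](Cc1ccc(O[Si](C(C)C)(C(C)C)C(C)C)cc1Br)c1cc(C(C)(C)C=C)c(OC)c(O[Si](C(C)C)(C(C)C)C(C)C)c1OC
F4 | step 15 | (2S)-2-Ar-3-[2-bromo-4-(triisopropylsilyloxy)phenyl]propan-1-ol | OC[C@@H](Cc1ccc(O[Si](C(C)C)(C(C)C)C(C)C)cc1Br)c1cc(C(C)(C)C=C)c(OC)c(O[Si](C(C)C)(C(C)C)C(C)C)c1OC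
F5 | step 15 | (3S)-3-Ar-7-(triisopropylsilyloxy)chroman | C=CC(C)(C)c1cc([C@H]2COc3cc(O[Si](C(C)C)(C(C)C)C(C)C)ccc3C2)c(OC)c(O[Si](C(C)C)(C(C)C)C(C)C)c1OC
F6 | step 4 | 2-[5-(2-hydroxyethyl)-2,4-dimethoxy-3-(triisopropylsilyloxy)phenyl]-2-methylpropanal | O=CC(C)(C)c1cc(CCO)c(OC)c(O[Si](C(C)C)(C(C)C)C(C)C)c1OC
F7 | step 13 | 4-hydroperoxy-4-[(2S)-2-Ar-3-(triethylsilyloxy)propyl]cyclohexa-2,5-dien-1-one | CC[Si](CC)(CC)OC[C@@H](CC1(OO)C=CC(=O)C=C1)c1cc(C(C)(C)C=C)c(OC)c(O[Si](C(C)C)(C(C)C)C(C)C)c1OC
F8 | step 13 | 4-hydroxy-4-[(2S)-2-Ar-3-(triethylsilyloxy)propyl]cyclohexa-2,5-dien-1-one | CC[Si](CC)(CC)OC[C@@H](CC1(O)C=CC(=O)C=C1)c1cc(C(C)(C)C=C)c(OC)c(O[Si](C(C)C)(C(C)C)C(C)C)c1OC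
F9 | step 13 | 4-hydroxy-4-[(2S)-2-Ar-3-hydroxypropyl]cyclohexa-2,5-dien-1-one | OC[C@@H](CC1(O)C=CC(=O)C=C1)c1cc(C(C)(C)C=C)c(OC)c(O[Si](C(C)C)(C(C)C)C(C)C)c1OC
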